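## Retrosynthetic overview

1. The last C–C disconnection lies between the side-chain carbinol carbon and the alkenyl CH: an (E)-alkenylzinc made from 3-ethynyl-isochromenone 21 adds to methyl ketone 32, then the silyl ethers are removed. The enabling feature is that the oxolane ring oxygen O1 sits on C2, α to the ketone carbon, so O1–C2–C=O closes a five-membered zinc chelate that fixes the carbonyl face; the sp carbon on C3 of the pyran ring gives the E-alkenyl metal by syn-hydroboration.
2. The pyran ring of 21 (O2–C3 bond) is closed by 6-endo oxa-Michael addition of the C1 alkoxide onto diynyl chloroenone 19, which comes from Negishi coupling of enol triflate 15, made by chlorination and triflation of cyclohexane-1,3-dione 13.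
3. Carbocycle 13 comes from intramolecular Claisen condensation of keto-lactone 11. Lactone 7 (ring-closing metathesis) is a temporary ring: its dihydroxylation sets C7 and C8 from C8a, which comes from an Ir-catalysed (hydroxymethyl)allylation of ethanol.
4. Ketone 32 comes from Brown (Z)-crotylboration of (S)-2-(benzyloxy)propanal, hydroboration, oxolane ring closure, debenzylation and oxidation.
5. Ring order: temporary δ-lactone, then carbocycle, then pyran in fragment A; oxolane in fragment B; the two fragments are joined in the last step but one.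

Key step: step 17

Assumption: the ligand antipode in step 1 and the borane antipode in step 12 are chosen by the accepted stereochemical models of these reagent classes; if a trial run showed the opposite sense, the other antipode would be used.

Abbreviations: TBS = tert-butyldimethylsilyl; TES = triethylsilyl; Ipc = isopinocampheyl; Cy = cyclohexyl. Ring positions of intermediates are quoted in the numbering of the target isochromenone (C1 to C8a) where this helps.

## Route

Step 1
Reactants: 1 ethanol; 2 4-ethenyl-1,3-dioxolan-2-one (vinyl ethylene carbonate, racemic)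
Product: 3 (2R,3R)-2-ethenylbutane-1,3-diol
Conditions: [Ir(cod)Cl]2 (2.5 mol%), (S)-Cl,MeO-BIPHEP (5 mol%), 4-cyano-3-nitrobenzoic acid (10 mol%), K3PO4 (5 mol%), 1 (3 equiv), THF, 70 °C, sealed tube
Reagents that add atoms: none
Why: Iridium-catalysed transfer-hydrogenative carbonyl (hydroxymethyl)allylation of the Krische type: ethanol is dehydrogenated to acetaldehyde, the carbonate ionises with loss of CO2 to a (hydroxymethyl)allyl iridium species, and the chiral bisphosphine should set C2 (the future C8a) in the anti diol, whose carbinol centre is erased in step 6.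

Step 2
Reactants: 3 (2R,3R)-2-ethenylbutane-1,3-diol; 4 2-methylprop-2-enoyl chloride
Product: 6 (2R,3R)-2-ethenyl-3-(TES-oxy)butyl 2-methylprop-2-enoate, via monoester 5 (not isolated)
Conditions: 4 (1.05 equiv), 2,4,6-collidine, CH2Cl2, −78 → −20 °C; then Et3SiCl, imidazole, 0 °C → rt
Reagents that add atoms: chlorotriethylsilane, CC[Si](Cl)(CC)CC
Why: Chemoselective acylation of the primary alcohol at low temperature followed by silylation of the secondary alcohol; no stereocentre is touched.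

Step 3
Reactants: 6 (2R,3R)-2-ethenyl-3-(TES-oxy)butyl 2-methylprop-2-enoate
Product: 7 (5R)-3-methyl-5-[(1R)-1-(TES-oxy)ethyl]-5,6-dihydro-2H-pyran-2-one
Conditions: second-generation Grubbs catalyst (H2IMes)(PCy3)Cl2Ru=CHPh (5 mol%), toluene (0.01 M), 80 °C
Reagents that add atoms: none
Why: Ring-closing olefin metathesis of the methacrylate with the vinyl group should close the δ-lactone and fix the Z geometry of the trisubstituted alkene (the future C7–C8 bond).

Step 4
Reactants: 7 (5R)-3-methyl-5-[(1R)-1-(TES-oxy)ethyl]-5,6-dihydro-2H-pyran-2-one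
Product: 8 (3R,4R,5S)-3,4-dihydroxy-3-methyl-5-[(1R)-1-(TES-oxy)ethyl]oxan-2-one
Conditions: OsO4 (5 mol%), N-methylmorpholine N-oxide (2 equiv), acetone/H2O (8:1), rt
Reagents that add atoms: N-methylmorpholine N-oxide, C[N+]1([O-])CCOCC1; water, O
Why: Upjohn syn-dihydroxylation: OsO4 should add to the lactone face opposite the bulky C5 side chain, which places the cis-diol (C7 and C8 of the target) trans to that substituent and therefore cis to the ring CH2O that becomes C1.

Step 5
Reactants: 8 (3R,4R,5S)-3,4-dihydroxy-3-methyl-5-[(1R)-1-(TES-oxy)ethyl]oxan-2-one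
Product: 9 (3R,4R,5R)-3,4-bis(TBS-oxy)-3-methyl-5-[(1R)-1-(TES-oxy)ethyl]oxan-2-one
Conditions: TBSOTf (3 equiv), 2,6-lutidine, CH2Cl2, 0 °C → rt
Reagents that add atoms: tert-butyldimethylsilyl trifluoromethanesulfonate, CC(C)(C)[Si](C)(C)OS(=O)(=O)C(F)(F)F
Why: Silyl triflate silylation of the secondary and the tertiary hydroxyl gives robust ethers that should survive every step up to the final fluoride treatment.

Step 6
Reactants: 9 (3R,4R,5R)-3,4-bis(TBS-oxy)-3-methyl-5-[(1R)-1-(TES-oxy)ethyl]oxan-2-one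
Product: 11 (3R,4R,5S)-5-acetyl-3,4-bis(TBS-oxy)-3-methyloxan-2-one, via alcohol 10 (not isolated)
Conditions: PPTS (0.2 equiv), MeOH/CH2Cl2, 0 °C; then Dess–Martin periodinane, NaHCO3, CH2Cl2, 0 °C → rt
Reagents that add atoms: none
Why: Acid-catalysed methanolysis should remove the more labile secondary triethylsilyl ether selectively, and buffered Dess–Martin oxidation gives the methyl ketone without disturbing the adjacent stereocentre.

Step 7
Reactants: 11 (3R,4R,5S)-5-acetyl-3,4-bis(TBS-oxy)-3-methyloxan-2-one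
Product: 13 (4R,5R,6S)-4,5-bis(TBS-oxy)-4-methyl-6-[(TES-oxy)methyl]cyclohexane-1,3-dione, via hydroxy dione 12 (not isolated)
Conditions: LiN(SiMe3)2 (2.2 equiv), THF, −78 → −30 °C; Et3SiCl (1.2 equiv), −78 → 0 °C; aq NH4Cl
Reagents that add atoms: chlorotriethylsilane, CC[Si](Cl)(CC)CC
Why: Intramolecular Claisen (Dieckmann-type) condensation: the kinetic methyl ketone enolate attacks the lactone carbonyl through a bicyclo[2.2.2] tetrahedral intermediate that collapses to the cyclohexane-1,3-dione enolate and the primary alkoxide, which is silylated in the same flask.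

Step 8
Reactants: 13 (4R,5R,6S)-4,5-bis(TBS-oxy)-4-methyl-6-[(TES-oxy)methyl]cyclohexane-1,3-dione
Product: 14 (4R,5R,6S)-4,5-bis(TBS-oxy)-2-chloro-4-methyl-6-[(TES-oxy)methyl]cyclohexane-1,3-dione (enolised at C2)
Conditions: N-chlorosuccinimide (1.05 equiv), CH2Cl2, 0 °C
Reagents that add atoms: N-chlorosuccinimide, O=C1CCC(=O)N1Cl
Why: Electrophilic chlorination of the 1,3-dione enol at its central carbon, the only enolisable position, installs the chlorine of C5 without regiochemical ambiguity.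

Step 9
Reactants: 14 (4R,5R,6S)-4,5-bis(TBS-oxy)-2-chloro-4-methyl-6-[(TES-oxy)methyl]cyclohexane-1,3-dione
Product: 15 (4R,5R,6S)-4,5-bis(TBS-oxy)-2-chloro-4-methyl-3-oxo-6-[(TES-oxy)methyl]cyclohex-1-en-1-yl trifluoromethanesulfonate
Conditions: Tf2O (1.2 equiv), Et3N (1.5 equiv), CH2Cl2, −78 °C
Reagents that add atoms: trifluoromethanesulfonic anhydride, O=S(=O)(OS(=O)(=O)C(F)(F)F)C(F)(F)F
Why: O-sulfonylation of the dione enolate should occur at the less hindered oxygen, the one remote from the fully substituted carbon that carries methyl and silyloxy groups, giving the vinylogous acyl triflate with the ketone next to that quaternary centre.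

Step 10
Reactants: 15 (4R,5R,6S)-4,5-bis(TBS-oxy)-2-chloro-4-methyl-3-oxo-6-[(TES-oxy)methyl]cyclohex-1-en-1-yl trifluoromethanesulfonate; 16 1,4-bis(trimethylsilyl)buta-1,3-diyne
Product: 19 (4S,5R,6R)-5,6-bis(TBS-oxy)-2-chloro-6-methyl-4-[(TES-oxy)methyl]-3-[4-(trimethylsilyl)buta-1,3-diyn-1-yl]cyclohex-2-en-1-one, via lithium diynide 17 (not isolated), via zinc diynide 18 (not isolated)
Conditions: 16 (1.5 equiv), MeLi·LiBr (1.5 equiv), THF, 0 °C → rt; ZnCl2 (1.6 equiv), 0 °C; then 15, Pd(PPh3)4 (5 mol%), THF, rt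
Reagents that add atoms: none
Why: Negishi alkynylation: monodesilylation of the bis-silyl diyne, transmetalation to zinc and palladium-catalysed coupling at the vinylogous acyl triflate, the vinylic C–Cl bond being inert under these conditions.

Step 11
Reactants: 19 (4S,5R,6R)-5,6-bis(TBS-oxy)-2-chloro-6-methyl-4-[(TES-oxy)methyl]-3-[4-(trimethylsilyl)buta-1,3-diyn-1-yl]cyclohex-2-en-1-one
Product: 21 (7R,8R,8aS)-7,8-bis(TBS-oxy)-5-chloro-3-ethynyl-7-methyl-1,7,8,8a-tetrahydro-6H-isochromen-6-one, via diynyl alcohol 20 (not isolated)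
Conditions: Bu4NF (2.2 equiv), THF, −20 → 0 °C
Reagents that add atoms: none
Why: Fluoride removes the primary triethylsilyl and the alkynyl trimethylsilyl groups, and the liberated alkoxide should close the pyran by 6-endo-dig conjugate (oxa-Michael) addition to the alkynyl chloroenone while the hindered TBS ethers survive at low temperature.

Step 12
Reactants: 22 (2S)-2-(benzyloxy)propanal; 23 (Z)-but-2-ene
Product: 26 (2S,3R,4S)-2-(benzyloxy)-4-methylhex-5-en-3-ol, via crotylpotassium 24 (not isolated), via crotylborane 25 (not isolated)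
Conditions: 23, KOt-Bu, n-BuLi, THF, −78 → −45 °C; (+)-B-methoxydiisopinocampheylborane, −78 °C; BF3·OEt2; 22, −78 °C; then NaOH, H2O2, 0 °C → rt
Reagents that add atoms: none
Why: Brown (Z)-crotylboration through a closed chair transition state: the Z geometry of the crotyl unit gives the syn relationship of hydroxyl and methyl, and the isopinocampheyl groups of the (+)-series reagent should direct attack to the Re face of the aldehyde, setting the centres that become C2 and C3 of the oxolane (the lactaldehyde centre is erased in step 16).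

Step 13
Reactants: 26 (2S,3R,4S)-2-(benzyloxy)-4-methylhex-5-en-3-ol
Product: 28 (3S,4R,5S)-5-(benzyloxy)-3-methylhexane-1,4-diol, via alkylborane 27 (not isolated)
Conditions: 9-BBN (2.2 equiv), THF, 0 °C → rt; then NaOH, H2O2, 0 °C → rt
Reagents that add atoms: hydrogen peroxide, OO
Why: Anti-Markovnikov hydroboration of the terminal alkene and oxidation of the C–B bond with retention give the primary alcohol without touching the stereocentres.

Step 14
Reactants: 28 (3S,4R,5S)-5-(benzyloxy)-3-methylhexane-1,4-diol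
Product: 30 (2R,3S)-2-[(1S)-1-(benzyloxy)ethyl]-3-methyloxolane, via tosylate 29 (not isolated)
Conditions: TsCl (1.05 equiv), pyridine, CH2Cl2, 0 °C; then KOt-Bu, THF, 0 °C → rt
Reagents that add atoms: none
Why: Selective sulfonylation of the primary alcohol and intramolecular Williamson etherification (5-exo-tet) at the CH2 carbon leave both stereocentres untouched and give the cis-2,3-disubstituted oxolane.

Step 15
Reactants: 30 (2R,3S)-2-[(1S)-1-(benzyloxy)ethyl]-3-methyloxolane
Product: 31 (1S)-1-[(2R,3S)-3-methyloxolan-2-yl]ethan-1-ol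
Conditions: H2 (1 atm), Pd/C (10 wt%), EtOAc, rt
Reagents that add atoms: none
Why: Hydrogenolysis of the benzyl ether, with no other reducible group present.

Step 16
Reactants: 31 (1S)-1-[(2R,3S)-3-methyloxolan-2-yl]ethan-1-ol
Product: 32 1-[(2R,3S)-3-methyloxolan-2-yl]ethan-1-one
Conditions: Dess–Martin periodinane, NaHCO3, CH2Cl2, 0 °C → rt
Reagents that add atoms: none
Why: Buffered Dess–Martin oxidation gives the methyl ketone under non-epimerising conditions, so the cis relationship at the α-carbon should be kept.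

Step 17
Reactants: 21 (7R,8R,8aS)-7,8-bis(TBS-oxy)-5-chloro-3-ethynyl-7-methyl-1,7,8,8a-tetrahydro-6H-isochromen-6-one; 32 1-[(2R,3S)-3-methyloxolan-2-yl]ethan-1-one
Product: 35 (7R,8R,8aS)-7,8-bis(TBS-oxy)-5-chloro-3-[(1E,3R)-3-hydroxy-3-[(2R,3S)-3-methyloxolan-2-yl]but-1-en-1-yl]-7-methyl-1,7,8,8a-tetrahydro-6H-isochromen-6-one, via alkenylborane 33 (not isolated), via alkenylzinc 34 (not isolated)
Conditions: 21, Cy2BH (1.1 equiv), toluene, 0 °C → rt; Me2Zn (1.2 equiv), −78 °C; then 32 (1.5 equiv) premixed with EtZnCl (1.5 equiv), toluene, −30 → 0 °C; aq NH4Cl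
Reagents that add atoms: none
Why: Syn-hydroboration of the terminal alkyne of 21 with the bulky Cy2BH places boron on the terminal carbon and defines the E-alkene, and boron-to-zinc exchange with Me2Zn gives the (E)-alkenyl(methyl)zinc 34 with retention. EtZnCl binds the carbonyl oxygen and the oxolane ring oxygen of 32 in a five-membered chelate, and the alkenyl group is delivered to the carbonyl face on the side of the C2 hydrogen, opposite to ring carbon C3 of the oxolane, which should give the R-configured tertiary carbinol (Cram chelate control by the adjacent C2 stereocentre). The closest known reaction type is the alkylzinc halide-promoted, chelation-controlled addition of hydroboration-derived alkenylzinc reagents to α-oxygenated ketones. No ring is closed; the step joins the two fragments at the fully substituted carbon and sets the sixth stereocentre and the alkene geometry in one operation. It needs chemoselectivity for the methyl ketone of 32 over the C6 carbonyl of the core and for the alkyne over the other π bonds: the C6 carbonyl is a doubly vinylogous ester flanked by the quaternary C7 and the chlorinated C5 and should be neither reduced by Cy2BH nor attacked by the alkenylzinc, and the enol ether and the tetrasubstituted chloroalkene are far less reactive toward Cy2BH than a terminal alkyne.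

Step 18
Reactants: 35 (7R,8R,8aS)-7,8-bis(TBS-oxy)-5-chloro-3-[(1E,3R)-3-hydroxy-3-[(2R,3S)-3-methyloxolan-2-yl]but-1-en-1-yl]-7-methyl-1,7,8,8a-tetrahydro-6H-isochromen-6-one
Product: 36 (7R,8R,8aS)-5-chloro-7,8-dihydroxy-3-[(1E,3R)-3-hydroxy-3-[(2R,3S)-3-methyloxolan-2-yl]but-1-en-1-yl]-7-methyl-1,7,8,8a-tetrahydro-6H-isochromen-6-one
Conditions: HF·pyridine, pyridine, THF, 0 °C → rt
Reagents that add atoms: none
Why: Fluoride-mediated cleavage of the two silyl ethers under pyridine-buffered conditions, which should spare the tertiary allylic alcohol and the dienol ether.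

## Compound list

1 | ethanol | CCO | starting material
2 | 4-ethenyl-1,3-dioxolan-2-one (racemic) | C=CC1COC(=O)O1 | starting material
3 | (2R,3R)-2-ethenylbutane-1,3-diol | C[C@@H](O)[C@@H](CO)C=C | intermediate
4 | 2-methylprop-2-enoyl chloride | CC(=C)C(Cl)=O | starting material
5 | (2R,3R)-2-ethenyl-3-hydroxybutyl 2-methylprop-2-enoate | C[C@@H](O)[C@@H](COC(=O)C(C)=C)C=C | intermediate (not isolated)
6 | (2R,3R)-2-ethenyl-3-(triethylsilyloxy)butyl 2-methylprop-2-enoate | C[C@@H](O[Si](CC)(CC)CC)[C@@H](COC(=O)C(C)=C)C=C | intermediate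
7 | (5R)-3-methyl-5-[(1R)-1-(triethylsilyloxy)ethyl]-5,6-dihydro-2H-pyran-2-one | C[C@@H](O[Si](CC)(CC)CC)[C@H]1COC(=O)C(C)=C1 | intermediate
8 | (3R,4R,5S)-3,4-dihydroxy-3-methyl-5-[(1R)-1-(triethylsilyloxy)ethyl]oxan-2-one | C[C@@H](O[Si](CC)(CC)CC)[C@H]1COC(=O)[C@](C)(O)[C@@H]1O | intermediate
9 | (3R,4R,5R)-3,4-bis(tert-butyldimethylsilyloxy)-3-methyl-5-[(1R)-1-(triethylsilyloxy)ethyl]oxan-2-one | C[C@@H](O[Si](CC)(CC)CC)[C@H]1COC(=O)[C@](C)(O[Si](C)(C)C(C)(C)C)[C@@H]1O[Si](C)(C)C(C)(C)C | intermediate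
10 | (3R,4R,5R)-3,4-bis(tert-butyldimethylsilyloxy)-5-[(1R)-1-hydroxyethyl]-3-methyloxan-2-one | C[C@@H](O)[C@H]1COC(=O)[C@](C)(O[Si](C)(C)C(C)(C)C)[C@@H]1O[Si](C)(C)C(C)(C)C | intermediate (not isolated)
11 | (3R,4R,5S)-5-acetyl-3,4-bis(tert-butyldimethylsilyloxy)-3-methyloxan-2-one | CC(=O)[C@H]1COC(=O)[C@](C)(O[Si](C)(C)C(C)(C)C)[C@@H]1O[Si](C)(C)C(C)(C)C | intermediate
12 | (4R,5R,6S)-4,5-bis(tert-butyldimethylsilyloxy)-6-(hydroxymethyl)-4-methylcyclohexane-1,3-dione (formed as its dilithium salt) | O=C1CC(=O)[C@](C)(O[Si](C)(C)C(C)(C)C)[C@H](O[Si](C)(C)C(C)(C)C)[C@@H]1CO | intermediate (not isolated)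
13 | (4R,5R,6S)-4,5-bis(tert-butyldimethylsilyloxy)-4-methyl-6-[(triethylsilyloxy)methyl]cyclohexane-1,3-dione | O=C1CC(=O)[C@](C)(O[Si](C)(C)C(C)(C)C)[C@H](O[Si](C)(C)C(C)(C)C)[C@@H]1CO[Si](CC)(CC)CC | intermediate
14 | (4R,5R,6S)-4,5-bis(tert-butyldimethylsilyloxy)-2-chloro-4-methyl-6-[(triethylsilyloxy)methyl]cyclohexane-1,3-dione (C2 enolised) | O=C1C(Cl)C(=O)[C@](C)(O[Si](C)(C)C(C)(C)C)[C@H](O[Si](C)(C)C(C)(C)C)[C@@H]1CO[Si](CC)(CC)CC | intermediate
15 | (4R,5R,6S)-4,5-bis(tert-butyldimethylsilyloxy)-2-chloro-4-methyl-3-oxo-6-[(triethylsilyloxy)methyl]cyclohex-1-en-1-yl trifluoromethanesulfonate | FC(F)(F)S(=O)(=O)OC1=C(Cl)C(=O)[C@](C)(O[Si](C)(C)C(C)(C)C)[C@H](O[Si](C)(C)C(C)(C)C)[C@@H]1CO[Si](CC)(CC)CC | intermediate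
16 | 1,4-bis(trimethylsilyl)buta-1,3-diyne | C[Si](C)(C)C#CC#C[Si](C)(C)C | starting material
17 | [4-(trimethylsilyl)buta-1,3-diyn-1-yl]lithium | [Li]C#CC#C[Si](C)(C)C | intermediate (not isolated)
18 | chloro[4-(trimethylsilyl)buta-1,3-diyn-1-yl]zinc | Cl[Zn]C#CC#C[Si](C)(C)C | intermediate (not isolated)
19 | (4S,5R,6R)-5,6-bis(tert-butyldimethylsilyloxy)-2-chloro-6-methyl-4-[(triethylsilyloxy)methyl]-3-[4-(trimethylsilyl)buta-1,3-diyn-1-yl]cyclohex-2-en-1-one | C[Si](C)(C)C#CC#CC1=C(Cl)C(=O)[C@](C)(O[Si](C)(C)C(C)(C)C)[C@H](O[Si](C)(C)C(C)(C)C)[C@@H]1CO[Si](CC)(CC)CC | intermediate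
20 | (4S,5R,6R)-3-(buta-1,3-diyn-1-yl)-5,6-bis(tert-butyldimethylsilyloxy)-2-chloro-4-(hydroxymethyl)-6-methylcyclohex-2-en-1-one | C#CC#CC1=C(Cl)C(=O)[C@](C)(O[Si](C)(C)C(C)(C)C)[C@H](O[Si](C)(C)C(C)(C)C)[C@@H]1CO | intermediate (not isolated)
21 | (7R,8R,8aS)-7,8-bis(tert-butyldimethylsilyloxy)-5-chloro-3-ethynyl-7-methyl-1,7,8,8a-tetrahydro-6H-isochromen-6-one | C#CC1=CC2=C(Cl)C(=O)[C@](C)(O[Si](C)(C)C(C)(C)C)[C@H](O[Si](C)(C)C(C)(C)C)[C@@H]2CO1 | intermediate
22 | (2S)-2-(benzyloxy)propanal | C[C@H](OCc1ccccc1)C=O | starting material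
23 | (Z)-but-2-ene | C/C=C\C | starting material
24 | (Z)-but-2-en-1-ylpotassium | C/C=C\C[K] | intermediate (not isolated)
25 | B-[(Z)-but-2-en-1-yl]diisopinocampheylborane, (+)-Ipc series from (−)-α-pinene | C/C=C\CB([C@H]1C[C@H]2C[C@@H]([C@@H]1C)C2(C)C)[C@H]1C[C@H]2C[C@@H]([C@@H]1C)C2(C)C | intermediate (not isolated)
26 | (2S,3R,4S)-2-(benzyloxy)-4-methylhex-5-en-3-ol | C[C@H]([C@@H](O)[C@H](C)OCc1ccccc1)C=C | intermediate
27 | (2S,3R,4S)-2-(benzyloxy)-6-(9-borabicyclo[3.3.1]nonan-9-yl)-4-methylhexan-3-ol | C[C@H]([C@@H](O)[C@H](C)OCc1ccccc1)CCB1C2CCCC1CCC2 | intermediate (not isolated)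
28 | (3S,4R,5S)-5-(benzyloxy)-3-methylhexane-1,4-diol | C[C@H]([C@@H](O)[C@H](C)OCc1ccccc1)CCO | intermediate
29 | (3S,4R,5S)-5-(benzyloxy)-4-hydroxy-3-methylhexyl 4-methylbenzenesulfonate | C[C@H]([C@@H](O)[C@H](C)OCc1ccccc1)CCOS(=O)(=O)c1ccc(C)cc1 | intermediate (not isolated)
30 | (2R,3S)-2-[(1S)-1-(benzyloxy)ethyl]-3-methyloxolane | C[C@H]1CCO[C@H]1[C@H](C)OCc1ccccc1 | intermediate
31 | (1S)-1-[(2R,3S)-3-methyloxolan-2-yl]ethan-1-ol | C[C@H]1CCO[C@H]1[C@H](C)O | intermediate
32 | 1-[(2R,3S)-3-methyloxolan-2-yl]ethan-1-one | C[C@H]1CCO[C@H]1C(C)=O | intermediate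
33 | dicyclohexyl[(E)-2-(core-3-yl)ethenyl]borane, core = (7R,8R,8aS)-7,8-bis(tert-butyldimethylsilyloxy)-5-chloro-7-methyl-6-oxo-1,7,8,8a-tetrahydro-6H-isochromene | C1CCC(CC1)B(/C=C/C1=CC2=C(Cl)C(=O)[C@](C)(O[Si](C)(C)C(C)(C)C)[C@H](O[Si](C)(C)C(C)(C)C)[C@@H]2CO1)C1CCCCC1 | intermediate (not isolated)
34 | methyl[(E)-2-(core-3-yl)ethenyl]zinc, same core as in 33 | C[Zn]/C=C/C1=CC2=C(Cl)C(=O)[C@](C)(O[Si](C)(C)C(C)(C)C)[C@H](O[Si](C)(C)C(C)(C)C)[C@@H]2CO1 | intermediate (not isolated)
35 | (7R,8R,8aS)-7,8-bis(tert-butyldimethylsilyloxy)-5-chloro-3-[(1E,3R)-3-hydroxy-3-[(2R,3S)-3-methyloxolan-2-yl]but-1-en-1-yl]-7-methyl-1,7,8,8a-tetrahydro-6H-isochromen-6-one | C[C@H]1CCO[C@H]1[C@](C)(O)/C=C/C1=CC2=C(Cl)C(=O)[C@](C)(O[Si](C)(C)C(C)(C)C)[C@H](O[Si](C)(C)C(C)(C)C)[C@@H]2CO1 | intermediate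
36 | (7R,8R,8aS)-5-chloro-7,8-dihydroxy-3-[(1E,3R)-3-hydroxy-3-[(2R,3S)-3-methyloxolan-2-yl]but-1-en-1-yl]-7-methyl-1,7,8,8a-tetrahydro-6H-isochromen-6-one | C[C@H]1CCO[C@H]1[C@](C)(O)/C=C/C1=CC2=C(Cl)C(=O)[C@](C)(O)[C@H](O)[C@@H]2CO1 | target

## Step count and risks

Total step count: 18. Longest linear sequence: 13 steps (steps 1 to 11, then 17 and 18); the ketone fragment takes 5 steps (12 to 16).

The three steps most likely to fail:

1. Step 17. The hydroboration may not stay confined to the terminal alkyne (slow reduction of the dienone carbonyl by the borane), the boron-to-zinc exchange may be sluggish on this electron-poor dienyl system, methyl instead of alkenyl may be transferred, or facial selectivity may erode if the chelate is not fully formed. The fallback makes the same bond on a small diyne and attaches the core afterwards; it sets out from 16, 32 and 15 and comes back at 35. Compound 16 is monodesilylated (MeLi·LiBr, then aq NH4Cl) to buta-1,3-diyn-1-yl(trimethyl)silane F1, kept in solution. Hydroboration of its terminal alkyne with Cy2BH, exchange with Me2Zn and EtZnCl-promoted chelation-controlled addition to 32 should give (2R,3E)-2-[(2R,3S)-3-methyloxolan-2-yl]-6-(trimethylsilyl)hex-3-en-5-yn-2-ol F2. K2CO3 in MeOH frees the terminal enyne (2R,3E)-2-[(2R,3S)-3-methyloxolan-2-yl]hex-3-en-5-yn-2-ol F3. Sonogashira coupling of F3 with triflate 15 (Pd(PPh3)4, CuI, i-Pr2NH, THF) gives the enynyl chloroenone F4. Bu4NF at 0 °C removes the primary silyl group to the primary alcohol F5, whose alkoxide closes the pyran by 6-endo oxa-Michael addition to give 35.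

2. Step 9. O-sulfonylation may show poor or reversed regioselectivity between the two enol oxygens, which would place the alkyne on the wrong ring carbon. The fallback uses the opposite regiochemical requirement of a Stork–Danheiser sequence; it sets out from 14 and 16 and comes back at 19. If the oxygen next to the quaternary carbon proves the more reactive one, kinetic O-methylation of 14 (Me2SO4, K2CO3, acetone) gives the methyl enol ether F6. The lithium diynide 17 (from 16 and MeLi·LiBr, with CeCl3, THF, −78 °C) adds 1,2 to the remaining ketone to give the tertiary alcohol F7. Mild aqueous acid (oxalic acid, wet THF) then hydrolyses the enol ether with allylic transposition and loss of methanol to give 19.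

3. Step 7. The base may form the internal enolate at the ring CH next to the ketone, which would expel the lactone carboxylate by β-elimination or scramble that stereocentre before C-acylation takes place. The fallback opens the lactone first, so that only a silyl ether sits β to the ketone; it sets out from 10 and comes back at 13. Aminolysis of 10 (MeNH(OMe)·HCl, i-PrMgCl, THF, −20 °C) gives the dihydroxy Weinreb amide F8. Selective silylation of the primary hydroxyl (Et3SiCl, imidazole, −40 °C) gives F9, and Dess–Martin oxidation gives the keto amide F10. LiN(SiMe3)2 (THF, −78 → 0 °C) then closes the ring by intramolecular acylation of the methyl ketone enolate, with loss of N,O-dimethylhydroxylamine, to give 13.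

## Further compounds

F1 | step 17 | buta-1,3-diyn-1-yl(trimethyl)silane | C#CC#C[Si](C)(C)C
F2 | step 17 | (2R,3E)-2-[(2R,3S)-3-methyloxolan-2-yl]-6-(trimethylsilyl)hex-3-en-5-yn-2-ol | C[C@H]1CCO[C@H]1[C@](C)(O)/C=C/C#C[Si](C)(C)C
F3 | step 17 | (2R,3E)-2-[(2R,3S)-3-methyloxolan-2-yl]hex-3-en-5-yn-2-ol | C[C@H]1CCO[C@H]1[C@](C)(O)/C=C/C#C
F4 | step 17 | (4S,5R,6R)-5,6-bis(tert-butyldimethylsilyloxy)-2-chloro-3-[(3E,5R)-5-hydroxy-5-[(2R,3S)-3-methyloxolan-2-yl]hex-3-en-1-yn-1-yl]-6-methyl-4-[(triethylsilyloxy)methyl]cyclohex-2-en-1-one | C[C@H]1CCO[C@H]1[C@](C)(O)/C=C/C#CC1=C(Cl)C(=O)[C@](C)(O[Si](C)(C)C(C)(C)C)[C@H](O[Si](C)(C)C(C)(C)C)[C@@H]1CO[Si](CC)(CC)CC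
F5 | step 17 | (4S,5R,6R)-5,6-bis(tert-butyldimethylsilyloxy)-2-chloro-4-(hydroxymethyl)-3-[(3E,5R)-5-hydroxy-5-[(2R,3S)-3-methyloxolan-2-yl]hex-3-en-1-yn-1-yl]-6-methylcyclohex-2-en-1-one | C[C@H]1CCO[C@H]1[C@](C)(O)/C=C/C#CC1=C(Cl)C(=O)[C@](C)(O[Si](C)(C)C(C)(C)C)[C@H](O[Si](C)(C)C(C)(C)C)[C@@H]1CO
F6 | step 9 | (4R,5R,6S)-4,5-bis(tert-butyldimethylsilyloxy)-2-chloro-3-methoxy-4-methyl-6-[(triethylsilyloxy)methyl]cyclohex-2-en-1-one | O=C1C(Cl)=C(OC)[C@](C)(O[Si](C)(C)C(C)(C)C)[C@H](O[Si](C)(C)C(C)(C)C)[C@@H]1CO[Si](CC)(CC)CC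
F7 | step 9 | (4R,5R,6S)-4,5-bis(tert-butyldimethylsilyloxy)-2-chloro-3-methoxy-4-methyl-6-[(triethylsilyloxy)methyl]-1-[4-(trimethylsilyl)buta-1,3-diyn-1-yl]cyclohex-2-en-1-ol (C1 epimers) | C[Si](C)(C)C#CC#CC1(O)C(Cl)=C(OC)[C@](C)(O[Si](C)(C)C(C)(C)C)[C@H](O[Si](C)(C)C(C)(C)C)[C@@H]1CO[Si](CC)(CC)CC
F8 | step 7 | (2R,3R,4R,5R)-2,3-bis(tert-butyldimethylsilyloxy)-5-hydroxy-4-(hydroxymethyl)-N-methoxy-N,2-dimethylhexanamide | CON(C)C(=O)[C@](C)(O[Si](C)(C)C(C)(C)C)[C@H](O[Si](C)(C)C(C)(C)C)[C@H](CO)[C@@H](C)O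
F9 | step 7 | (2R,3R,4R,5R)-2,3-bis(tert-butyldimethylsilyloxy)-5-hydroxy-N-methoxy-N,2-dimethyl-4-[(triethylsilyloxy)methyl]hexanamide | CON(C)C(=O)[C@](C)(O[Si](C)(C)C(C)(C)C)[C@H](O[Si](C)(C)C(C)(C)C)[C@H](CO[Si](CC)(CC)CC)[C@@H](C)O
F10 | step 7 | (2R,3R,4S)-2,3-bis(tert-butyldimethylsilyloxy)-N-methoxy-N,2-dimethyl-5-oxo-4-[(triethylsilyloxy)methyl]hexanamide | CON(C)C(=O)[C@](C)(O[Si](C)(C)C(C)(C)C)[C@H](O[Si](C)(C)C(C)(C)C)[C@H](CO[Si](CC)(CC)CC)C(C)=O
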